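## Retrosynthetic overview
1. The target comes from its tris-silyl ether. The C4″ hydroxyl is put in last, by allylic hydroxylation of an (S)-γ-cyclogeranyl flavone on the face anti to the benzylic arm.
2. The exocyclic methylene and the free 5-OH are unveiled together, by Hofmann-type opening of the tertiary ether of a trans-fused ring D/ring E (hexahydroxanthene) flavone.
3. Rings D and E close in one chiral-acid cascade from the 5-O-geranyl ether, which forms the C6–C1″, C2″–C7″ and C3″–O5 bonds. The cascade is a [1,3] O-to-C geranyl shift followed by a cation–olefin bicyclisation.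
4. The 5-O-geranyl ether comes from luteolin (rings A, B and C are bought) and geraniol.
5. Ring order: A, B and C are present from the start, D and E close together, and E is then reopened.

Locants: flavone numbering for rings A–C. Geranyl numbering for the terpene part: C1″ benzylic CH2, C2″ ring CH, C3″ carbon bearing C10″, C4″ carbinol carbon, C7″ CMe2.

Assumption: the (R)-binaphthol·SnCl4 acid is taken to fold the chain in the "normal" (ambrox-type) sense, which gives C2″(S). The antipodal ligand is equally available.

## Route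

Step 1
Reactants: 1 luteolin
Product: 2 7,3',4'-tris-O-TBS-luteolin (5-OH free)
Conditions: TBSCl (3.3 equiv), imidazole, DMF, 0 °C to rt
Reagents that add atoms: tert-butyldimethylsilyl chloride, CC(C)(C)[Si](C)(C)Cl
Why: Silyl ether formation; the 5-OH is locked in a hydrogen bond to the C4 carbonyl and does not react, so only the 7-, 3'- and 4'-phenols are capped, and no stereocentre is involved.

Step 2
Reactants: 2 7,3',4'-tris-O-TBS-luteolin; 3 geraniol
Product: 4 5-O-geranyl-7,3',4'-tris-O-TBS-luteolin
Conditions: PPh3, DIAD, THF, 0 °C to rt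
Reagents that add atoms: none
Why: Mitsunobu etherification; the only remaining acidic OH displaces the activated primary allylic alcohol by SN2 under neutral conditions that spare the aryl silyl ethers and the E-alkene, and no stereocentre is formed.

Step 3
Reactants: 4 5-O-geranyl-7,3',4'-tris-O-TBS-luteolin
Product: 6 trans-fused ring D/ring E flavone (O5 bonded to C3″; C2″ S; C3″ S; C2″-H anti to C3″-CH3), via 6-C-geranylflavone 5 (not isolated)
Conditions: SnCl4 (2.2 equiv), (R)-2-(2-fluorobenzyloxy)-2'-hydroxy-1,1'-binaphthyl (2.4 equiv), toluene, −78 °C, 2–3 d; aq. NaHCO3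
Reagents that add atoms: none
Why: Proposed new method: SnCl4 chelated between C4=O and the 5-O-ether ionises the allylic C–O bond and the tight geranyl cation/tin phenoxide pair collapses at C6, the only free ortho carbon ([1,3] shift to 5); the chiral SnCl4·binaphthol proton source then protonates the terminal isopropylidene of the chair-folded chain and the E-alkene is attacked anti by C7″ and by O5, closing rings D and E in one event with a trans junction and setting C2″(S) and C3″(S); the closest known reaction type is the Lewis-acid-assisted chiral Brønsted acid rearrangement/polyene cyclisation of simple geranyl aryl ethers to trans-hexahydroxanthenes.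

Step 4
Reactants: 6 trans-fused ring D/ring E flavone
Product: 8 6-{[(1S)-2,2-dimethyl-6-methylidenecyclohexyl]methyl}-7,3',4'-tris-O-TBS-luteolin, via 5-O-TMS ether 7 (not isolated)
Conditions: TMSOTf (3 equiv), 2,6-lutidine (5 equiv), CH2Cl2, −20 °C to rt; then pH 7 buffer/MeOH
Reagents that add atoms: none
Why: Proposed new method: silylation at the C4 carbonyl/O5 turns the tertiary alkyl aryl ether (a vinylogous tert-alkyl ester) into a leaving group; because the C3″–O bond is equatorial on trans-fused ring D, only a C10″ methyl hydrogen can lie antiperiplanar, so the hindered base removes it in a Hofmann-type E2 that gives the exocyclic methylene without touching C2″; the closest known types are TMSOTf/2,6-lutidine cleavage of tert-butyl ethers and esters and the exocyclic-alkene rule for equatorial tertiary methylcarbinol derivatives.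

Step 5
Reactants: 8 (S)-γ-cyclogeranyl flavone
Product: 9 7,3',4'-tris-O-TBS derivative of the target
Conditions: SeO2 (0.3 equiv), t-BuOOH (2.5 equiv), CH2Cl2, 0 °C to rt, stopped at about 80% conversion
Reagents that add atoms: selenium dioxide, O=[Se]=O (transfers the oxygen and is regenerated); tert-butyl hydroperoxide, CC(C)(C)OO (net oxygen source)
Why: SeO2/t-BuOOH allylic hydroxylation (ene reaction, then [2,3]-sigmatropic shift) keeps the methylene exocyclic and delivers oxygen to the C4″–H on the face opposite the C2″ arm, as labd-8(17)-enes give axial 7-alcohols; this sets C4″(S) trans to the arm, while the shielded tertiary C2″–H stays untouched.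

Step 6
Reactants: 9 tris-O-TBS derivative of the target
Product: 10 target
Conditions: Et3N·3HF, THF, 0 °C to rt, Ar
Reagents that add atoms: none
Why: Fluoride desilylation in a slightly acidic medium removes the three aryl TBS ethers without ionising the allylic alcohol, moving the alkene or oxidising the catechol, and no stereocentre is touched.

## Compound list
1 | luteolin | O=c1cc(-c2ccc(O)c(O)c2)oc2cc(O)cc(O)c12 | starting material
2 | 7,3',4'-tris-O-TBS-luteolin | O=c1cc(-c2ccc(O[Si](C)(C)C(C)(C)C)c(O[Si](C)(C)C(C)(C)C)c2)oc2cc(O[Si](C)(C)C(C)(C)C)cc(O)c12 | intermediate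
3 | geraniol | CC(C)=CCC/C(C)=C/CO | starting material
4 | 5-O-geranyl-7,3',4'-tris-O-TBS-luteolin | O=c1cc(-c2ccc(O[Si](C)(C)C(C)(C)C)c(O[Si](C)(C)C(C)(C)C)c2)oc2cc(O[Si](C)(C)C(C)(C)C)cc(OC/C=C(\C)CCC=C(C)C)c12 | intermediate
5 | 6-C-geranyl-7,3',4'-tris-O-TBS-luteolin | O=c1cc(-c2ccc(O[Si](C)(C)C(C)(C)C)c(O[Si](C)(C)C(C)(C)C)c2)oc2cc(O[Si](C)(C)C(C)(C)C)c(C/C=C(\C)CCC=C(C)C)c(O)c12 | intermediate
6 | trans-fused ring D/ring E flavone (C2″ S, C3″ S) | CC1(C)CCC[C@]2(C)Oc3c(C[C@@H]12)c(O[Si](C)(C)C(C)(C)C)cc4oc(-c5ccc(O[Si](C)(C)C(C)(C)C)c(O[Si](C)(C)C(C)(C)C)c5)cc(=O)c34 | intermediate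
7 | 5-O-TMS ether of 8 | C=C1[C@@H](Cc2c(O[Si](C)(C)C(C)(C)C)cc3oc(-c4ccc(O[Si](C)(C)C(C)(C)C)c(O[Si](C)(C)C(C)(C)C)c4)cc(=O)c3c2O[Si](C)(C)C)C(C)(C)CCC1 | intermediate
8 | (S)-γ-cyclogeranyl-7,3',4'-tris-O-TBS-luteolin | C=C1[C@@H](Cc2c(O[Si](C)(C)C(C)(C)C)cc3oc(-c4ccc(O[Si](C)(C)C(C)(C)C)c(O[Si](C)(C)C(C)(C)C)c4)cc(=O)c3c2O)C(C)(C)CCC1 | intermediate
9 | 7,3',4'-tris-O-TBS derivative of the target | C=C1[C@@H](Cc2c(O[Si](C)(C)C(C)(C)C)cc3oc(-c4ccc(O[Si](C)(C)C(C)(C)C)c(O[Si](C)(C)C(C)(C)C)c4)cc(=O)c3c2O)C(C)(C)CC[C@@H]1O | intermediate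
10 | target | C=C1[C@@H](Cc2c(O)cc3oc(-c4ccc(O)c(O)c4)cc(=O)c3c2O)C(C)(C)CC[C@@H]1O | target

## Step count and risks
Total steps: 6. Longest linear sequence: 6 (from luteolin).

**Step 3.** The geranyl group may be lost or may migrate to C8. The fallback makes the C6–C1″ bond by cross-coupling instead of by rearrangement. It sets out from 2, which is iodinated ortho to the free 5-OH with BnMe3N·ICl2/CaCO3 to give 6-iodo-7,3',4'-tris-O-TBS-luteolin F1. Stille allylation of this iodide with geranyltributylstannane (Pd(PPh3)4, LiCl, DMF) gives 5 as an isolated compound. The route is rejoined at 5, which is bicyclised to 6 with the same SnCl4·binaphthol acid.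

**Step 4.** The alkene regiochemistry of the ring E opening may go wrong.

**Step 5.** Site or face selectivity may be poor, or over-oxidation may occur. The fallback sets C4″ by reagent-controlled reduction instead of by substrate-controlled oxidation. It sets out from 8, which is oxidised fully (SeO2/t-BuOOH, then Dess–Martin periodinane on the crude mixture) to the 4″-oxo-3″-methylidene enone F2. This enone is reduced 1,2 with (R)-2-methyl-CBS-oxazaborolidine [(R)-1-methyl-3,3-diphenylhexahydropyrrolo[1,2-c][1,3,2]oxazaborole] and BH3·SMe2 to the (S)-carbinol. The route is rejoined at 9.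

Further compounds
F1 | step 3 | 6-iodo-7,3',4'-tris-O-TBS-luteolin | O=c1cc(-c2ccc(O[Si](C)(C)C(C)(C)C)c(O[Si](C)(C)C(C)(C)C)c2)oc2cc(O[Si](C)(C)C(C)(C)C)c(I)c(O)c12
F2 | step 5 | 4″-oxo-3″-methylidene enone (C2″ S) | C=C1[C@@H](Cc2c(O[Si](C)(C)C(C)(C)C)cc3oc(-c4ccc(O[Si](C)(C)C(C)(C)C)c(O[Si](C)(C)C(C)(C)C)c4)cc(=O)c3c2O)C(C)(C)CCC1=O
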